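**Retrosynthetic overview**

1. Target 10 ⇒ deoxybenzoin propargyl ether 5 plus one carbon from DMF-DMA. Rings C (pyranone) and D (2,2-dimethylpyran) are opened together; forward, one flask closes C by enaminone annulation and D by propargyl Claisen/oxa-6π ring closure.
2. 5 ⇒ triol deoxybenzoin 3 + 3-chloro-3-methylbut-1-yne 4, by site-selective O-alkylation of the ring B phenol through the dianion, with no protecting group.
3. 3 ⇒ resorcinol 1 + homovanillic acid 2, by Friedel–Crafts acylation.
4. Ring order: rings A and B are bought; ring C, then ring D, are both formed in the last operation.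

Assumption: the target has no stereocentre and no stereogenic double bond (the ring alkene is fixed cis), so it is achiral and there is no enantiomer to control.

**Route**

Step 1
Reactants: 1 resorcinol; 2 homovanillic acid (4-hydroxy-3-methoxyphenylacetic acid)
Product: 3 1-(2,4-dihydroxyphenyl)-2-(4-hydroxy-3-methoxyphenyl)ethan-1-one
Conditions: BF3·OEt2 (as solvent), 85 °C, 2 h, N2; then aq NaOAc
Reagents that add atoms: none
Why: Friedel–Crafts (Nencki-type) acylation of the very electron-rich resorcinol by the BF3-activated arylacetic acid goes to C4 (para to one OH, ortho to the other), the product ketone is deactivated against a second acylation, and the free guaiacol OH and the aryl methyl ether tolerate BF3·OEt2 at this temperature; no stereocentre is formed.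

Step 2
Reactants: 3 1-(2,4-dihydroxyphenyl)-2-(4-hydroxy-3-methoxyphenyl)ethan-1-one; 4 3-chloro-3-methylbut-1-yne
Product: 5 1-(2,4-dihydroxyphenyl)-2-[3-methoxy-4-(2-methylbut-3-yn-2-yloxy)phenyl]ethan-1-one
Conditions: t-BuOK (2.05 equiv), DMF, 0 °C, 20 min; then 4 (1.2 equiv), CuCl (5 mol %), 0 °C → rt, 12 h, Ar; aq NH4Cl
Reagents that add atoms: none
Why: Copper-catalysed propargylic O-alkylation (Williamson-type etherification through a copper acetylide/allenylidene) of the dianion of 3: two equivalents of base remove the 4-OH and the ring B OH protons, the 4-oxide is a weakly nucleophilic vinylogous carboxylate and the 2-OH stays locked in its hydrogen bond to the ketone, so the more basic guaiacolate oxygen captures the electrophile, the same principle as the dianion-controlled 4'-O-alkylation of 7,4'-dihydroxyisoflavones; no stereocentre is formed.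

Step 3
Reactants: 5 1-(2,4-dihydroxyphenyl)-2-[3-methoxy-4-(2-methylbut-3-yn-2-yloxy)phenyl]ethan-1-one
Product: 10 7-hydroxy-3-(8-methoxy-2,2-dimethyl-2H-chromen-6-yl)-4H-chromen-4-one, via enaminone 6 (not isolated), via isoflavone propargyl ether 7 (not isolated), via allenylphenol 8 (not isolated), via o-quinone methide 9 (not isolated)
Conditions: DMF-DMA (1.3 equiv), DMF, 90 °C, 2 h; then N2 sweep, 155 °C, 6 h
Reagents that add atoms: N,N-dimethylformamide dimethyl acetal (DMF-DMA), COC(OC)N(C)C
Why: Proposed new method: a one-flask merger of two known thermal reactions, in which at 90 °C the amide acetal condenses at the activated CH2 to enaminone 6 and the chelated 2-OH adds to it and expels HNMe2 to close ring C (closest known type: the deoxybenzoin/DMF-DMA isoflavone synthesis, which tolerates a free 7-OH), the N2 sweep then removes the volatiles (MeOH, HNMe2, excess acetal) so that neither the 7-OH is methylated nor the alkyne attacked, and at 155 °C the aryl 1,1-dimethylpropargyl ether undergoes an aromatic propargyl Claisen rearrangement to its only free ortho position followed by enolisation, 1,5-hydrogen shift and oxa-6π electrocyclisation to close ring D (closest known type: the thermal propargyl ether chromene synthesis in DMF or N,N-diethylaniline); no stereocentre is formed.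

**Compound list**

1 | resorcinol (benzene-1,3-diol) | Oc1cccc(O)c1 | starting material
2 | homovanillic acid (4-hydroxy-3-methoxyphenylacetic acid) | COc1cc(CC(=O)O)ccc1O | starting material
3 | 1-(2,4-dihydroxyphenyl)-2-(4-hydroxy-3-methoxyphenyl)ethan-1-one | COc1cc(CC(=O)c2ccc(O)cc2O)ccc1O | intermediate
4 | 3-chloro-3-methylbut-1-yne | C#CC(C)(C)Cl | starting material
5 | 1-(2,4-dihydroxyphenyl)-2-[3-methoxy-4-(2-methylbut-3-yn-2-yloxy)phenyl]ethan-1-one | COc1cc(CC(=O)c2ccc(O)cc2O)ccc1OC(C)(C)C#C | intermediate
6 | enaminone: 3-(dimethylamino)-1-(2,4-dihydroxyphenyl)-2-[3-methoxy-4-(2-methylbut-3-yn-2-yloxy)phenyl]prop-2-en-1-one (alkene geometry not fixed) | COc1cc(C(=CN(C)C)C(=O)c2ccc(O)cc2O)ccc1OC(C)(C)C#C | intermediate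
7 | isoflavone propargyl ether: 7-hydroxy-3-[3-methoxy-4-(2-methylbut-3-yn-2-yloxy)phenyl]-4H-chromen-4-one | COc1cc(-c2coc3cc(O)ccc3c2=O)ccc1OC(C)(C)C#C | intermediate
8 | allenylphenol: 7-hydroxy-3-[4-hydroxy-3-methoxy-5-(3-methylbuta-1,2-dien-1-yl)phenyl]-4H-chromen-4-one | COc1cc(-c2coc3cc(O)ccc3c2=O)cc(C=C=C(C)C)c1O | intermediate
9 | o-quinone methide: 7-hydroxy-3-[(3Z)-5-methoxy-3-(3-methylbut-2-en-1-ylidene)-4-oxocyclohexa-1,5-dien-1-yl]-4H-chromen-4-one | COC1=CC(-c2coc3cc(O)ccc3c2=O)=C/C(=C/C=C(C)C)C1=O | intermediate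
10 | 7-hydroxy-3-(8-methoxy-2,2-dimethyl-2H-chromen-6-yl)-4H-chromen-4-one | COc1cc(-c2coc3cc(O)ccc3c2=O)cc2c1OC(C)(C)C=C2 | target

**Totals**

Total step count: 3. Longest linear sequence: 3 (1 + 2 → 3 → 5 → 10).

**Steps most likely to fail, with fallbacks**

Step 2 is the most likely to fail, because the 4-O ether or the bis-ether may form alongside 5. The fallback sets out from 3 and comes back at 5. In the monoanion regime (K2CO3 1.0 equiv, allyl bromide 1.0 equiv, acetone, rt) only the most acidic 4-OH is alkylated, giving 1-[2-hydroxy-4-(prop-2-en-1-yloxy)phenyl]-2-(4-hydroxy-3-methoxyphenyl)ethan-1-one F1. The ring B phenol, now the only reactive one, is etherified with 4 (K2CO3, KI, CuCl cat., acetone, 56 °C) to give 1-[2-hydroxy-4-(prop-2-en-1-yloxy)phenyl]-2-[3-methoxy-4-(2-methylbut-3-yn-2-yloxy)phenyl]ethan-1-one F2. Pd(PPh3)4 (2 mol %) with morpholine in THF at rt then removes the allyl group and returns 5.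

Step 3 is next, because the 7-OH may be methylated by the acetal, the terminal alkyne may be attacked, or the Claisen stage may stall. The fallback sets out from 5 and comes back at 10. The two ring closures are uncoupled and ring D is closed first without heat: Ph3PAuNTf2 (2 mol %) in CH2Cl2 at rt effects 6-endo hydroarylation of the propargyl ether to give 1-(2,4-dihydroxyphenyl)-2-(8-methoxy-2,2-dimethyl-2H-chromen-6-yl)ethan-1-one F3. DMF-DMA (1.2 equiv) in THF at 65 °C then closes ring C through the enaminone 3-(dimethylamino)-1-(2,4-dihydroxyphenyl)-2-(8-methoxy-2,2-dimethyl-2H-chromen-6-yl)prop-2-en-1-one F4 (not isolated) and gives 10.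

Step 1 is the least risky of the three; it could fail through over-acylation or partial O-demethylation in hot BF3·OEt2. The fallback sets out from 1 and comes back at 3. A Hoesch reaction of 1 with bought 2-(4-hydroxy-3-methoxyphenyl)acetonitrile F5 (ZnCl2, HCl gas, Et2O, 0 °C) precipitates 1-(2,4-dihydroxyphenyl)-2-(4-hydroxy-3-methoxyphenyl)ethan-1-iminium chloride F6, which is hydrolysed in water at 100 °C to 3.

**Further compounds**

F1 | step 2 | 1-[2-hydroxy-4-(prop-2-en-1-yloxy)phenyl]-2-(4-hydroxy-3-methoxyphenyl)ethan-1-one | COc1cc(CC(=O)c2ccc(OCC=C)cc2O)ccc1O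
F2 | step 2 | 1-[2-hydroxy-4-(prop-2-en-1-yloxy)phenyl]-2-[3-methoxy-4-(2-methylbut-3-yn-2-yloxy)phenyl]ethan-1-one | COc1cc(CC(=O)c2ccc(OCC=C)cc2O)ccc1OC(C)(C)C#C
F3 | step 3 | 1-(2,4-dihydroxyphenyl)-2-(8-methoxy-2,2-dimethyl-2H-chromen-6-yl)ethan-1-one | COc1cc(CC(=O)c2ccc(O)cc2O)cc2c1OC(C)(C)C=C2
F4 | step 3 | 3-(dimethylamino)-1-(2,4-dihydroxyphenyl)-2-(8-methoxy-2,2-dimethyl-2H-chromen-6-yl)prop-2-en-1-one (alkene geometry not fixed) | COc1cc(C(=CN(C)C)C(=O)c2ccc(O)cc2O)cc2c1OC(C)(C)C=C2
F5 | step 1 | 2-(4-hydroxy-3-methoxyphenyl)acetonitrile (bought) | COc1cc(CC#N)ccc1O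
F6 | step 1 | 1-(2,4-dihydroxyphenyl)-2-(4-hydroxy-3-methoxyphenyl)ethan-1-iminium chloride | COc1cc(CC(=[NH2+])c2ccc(O)cc2O)ccc1O.[Cl-]
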